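**Plan**

1. Numbering as in abscisic acid: ring C1'–C6' (C7' = CH3 on C2', C8' = CH2O and C9' = CH3 on C6'), chain C1–C5. Retrosynthesis cuts C3–C4 (Stille), the C8'O–acyl ester bond, C4=C5 (chromium stannyl olefination of a C5 aldehyde), and then both ring bonds C3'–C4' and C1'–C6' at once.
2. Enabling feature: the 4-hydroxycyclohex-2-enone ring (C4'=O, C2'=C3', fully substituted C1' and C6') is the ring-closed isomer of a 3-oxido-hexatriene C1'=C2'–C3'=C4'(O–)–C5'=C6'.
3. Temporary ring: O1' and C5 on C1' are tied into a 2-tert-butyl-1,3-dioxolan-4-one, absent from the target. It makes C3' the γ-carbon of a dienolate and C1' a chiral, captodative triene terminus; it is opened again after the ring is made.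
4. Forward: dioxolanone silyl dienolate (C1'–C3', C5, C7') plus (E)-enoyl chloride (C4'–C6', C8', C9') give acylation at C3' and 6π closure of C1'–C6' in one flask. Then lactone → lactol → (E)-alkenylstannane, release of 8'-OH, esterification with the glutarate half ester, and a final Stille coupling with (Z)-3-iodobut-2-enoic acid.
5. Stereochemistry: the acetal carbon (from (S)-2-hydroxy-3-methylbutanoic acid) fixes C1' by approach anti to tert-butyl; disrotation with the E-enone fixes C6' relative to C1'; esterase desymmetrisation fixes the glutarate carbinol; 4E comes from the chromium olefination and 2Z from the iodo acid.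

Key step: step 7

Remark: the esterase hydrolysis in step 12 is taken to give the (S)-half ester, as recalled for this diester and to be confirmed by correlation with mevalonolactone; if its enantiomeric purity is insufficient it is raised by crystallising a salt with a chiral amine.

**Route**

Step 1
Reactants: 1 (S)-2-hydroxy-3-methylbutanoic acid; 2 pivalaldehyde
Product: 3 (2S,5S)-2-tert-butyl-5-(propan-2-yl)-1,3-dioxolan-4-one
Conditions: TsOH·H2O (cat.), H2SO4 (cat.), pentane, reflux, Dean–Stark trap; cis isomer purified by distillation or crystallisation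
Reagents that add atoms: none
Why: Acid-catalysed acetalisation with azeotropic removal of water should favour the cis-2,5-disubstituted dioxolanone, so the carbinol centre of 1 sets the new acetal carbon as 2S (self-regeneration-of-stereocentres acetal).

Step 2
Reactants: 3
Product: 5 (2S)-2-tert-butyl-5-(propan-2-ylidene)-1,3-dioxolan-4-one, via bromo-dioxolanone 4 (not isolated)
Conditions: NBS, AIBN (cat.), CCl4, reflux; filter; then DBU, CH2Cl2, 0 → 23 °C
Reagents that add atoms: none
Why: Wohl–Ziegler bromination at the captodative C5–H and E2 loss of HBr toward the only β-hydrogen (the isopropyl methine) should give the tetrasubstituted alkylidene lactone, with the acetal stereocentre untouched.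

Step 3
Reactants: 5
Product: 7 (2S)-2-tert-butyl-4-(prop-1-en-2-yl)-5-[(trimethylsilyl)oxy]-1,3-dioxole, via lithium dienolate 6 (not isolated)
Conditions: LDA (commercial solution), THF, −78 °C; then Me3SiCl, −78 → 0 °C; pentane, filter, used crude
Reagents that add atoms: chlorotrimethylsilane, C[Si](C)(C)Cl
Why: Kinetic γ-deprotonation of the β,β-dimethyl alkylidene lactone and O-silylation (silyl ketene acetal formation) should give the 2-silyloxydiene whose terminal CH2 is the future C3'.

Step 4
Reactants: 8 1-[(tert-butyldimethylsilyl)oxy]propan-2-one; 9 triethyl phosphonoacetate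
Product: 10 ethyl (E)-4-[(tert-butyldimethylsilyl)oxy]-3-methylbut-2-enoate
Conditions: NaH, THF, 0 → 23 °C; Z isomer removed by chromatography
Reagents that add atoms: none
Why: Horner–Wadsworth–Emmons olefination of the ketone should favour the E ester (ester trans to CH2OTBS), and this geometry later places CH3 inside and CH2O outside at C6'.

Step 5
Reactants: 10
Product: 11 (E)-4-[(tert-butyldimethylsilyl)oxy]-3-methylbut-2-enoic acid
Conditions: LiOH·H2O, THF/MeOH/H2O, 23 °C; then 1 M HCl to pH 4, 0 °C
Reagents that add atoms: lithium hydroxide, [Li+].[OH-]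
Why: Ester saponification, in which the primary silyl ether and the trisubstituted E-alkene should be stable to hydroxide at room temperature.

Step 6
Reactants: 11
Product: 12 (E)-4-[(tert-butyldimethylsilyl)oxy]-3-methylbut-2-enoyl chloride
Conditions: 1-chloro-N,N,2-trimethylprop-1-en-1-amine, CH2Cl2, 0 → 23 °C; used as solution
Reagents that add atoms: 1-chloro-N,N,2-trimethylprop-1-en-1-amine, CC(C)=C(Cl)N(C)C
Why: Chloride transfer from the α-chloroenamine forms the acid chloride under neutral conditions, so no HCl is present to cleave the silyl ether or isomerise the alkene.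

Step 7
Reactants: 7 (2S)-2-tert-butyl-4-(prop-1-en-2-yl)-5-[(trimethylsilyl)oxy]-1,3-dioxole; 12 (E)-4-[(tert-butyldimethylsilyl)oxy]-3-methylbut-2-enoyl chloride
Product: 15 (2S,5R,10S)-2-tert-butyl-10-{[(tert-butyldimethylsilyl)oxy]methyl}-6,10-dimethyl-1,3-dioxaspiro[4.5]dec-6-ene-4,8-dione, via γ-acyl dienone 13 (not isolated), via oxidotriene salt 14 (not isolated)
Conditions: ZnBr2 (10 mol%), CH2Cl2, −78 → 0 °C; then DBU (1.5 equiv), 0 → 23 °C (40 °C if slow); aq. NH4Cl
Reagents that add atoms: none
Why: Proposed new method: the silyl dienolate 7 should be acylated by 12 at its unhindered terminal carbon C3' (ZnBr2-promoted vinylogous acylation; attack at the ring carbon would build a quaternary centre) to give 13, whose C3' methylene, α to the new ketone and vinylogous to the lactone carbonyl, is deprotonated by DBU to the 3-oxido-hexatriene 14 (C1'=C2'–C3'=C4'(O–)–C5'=C6'), which closes the C1'–C6' bond by thermal disrotatory 6π electrocyclisation, equivalent to a 6-endo-trig vinylogous Michael addition of the dioxolanone α-carbon. The closest known reaction types are the γ-acylation of silyl dienolates by acid chlorides and the charge-accelerated 6π closure of 2-oxido-trienes (from cross-conjugated dienones and base) to cyclohexenones; joining them in one flask with a dioxolanone-bound terminus is not known. The one ring formed, the six-membered carbocycle, closes suprafacially at both termini. C1' is set by the tert-butyl acetal carbon, because C6' can reach the planar dioxolanone terminus only on the face opposite tert-butyl (the facial rule of alkylations of these enolates), and C6' is set relative to C1' by the disrotation, which brings the two inside groups (ring oxygen on C1', CH3 on C6' of the E-enone) to one face and the two outside groups (lactone carbonyl, CH2OTBS) to the other. The step needs γ- rather than α- or O-acylation (sterics and Lewis acid activation of the acid chloride), closure through the rotamer with the ring oxygen inside (the W-shaped vinylogous carboxylate keeps the charged oxygens apart and the carbonyl out of the forming bond), and an intact E geometry at C5'=C6' (DBU is too weak to enolise toward C8' or C9').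

Step 8
Reactants: 15
Product: 17 (2S,5R,10S)-2-tert-butyl-10-{[(tert-butyldimethylsilyl)oxy]methyl}-4-hydroxy-6,10-dimethyl-1,3-dioxaspiro[4.5]dec-6-en-8-one (C4 epimers), via lithium dienolate 16 (not isolated)
Conditions: LiHMDS (commercial solution, 1.05 equiv), THF, −78 °C; then DIBAL-H (1.3 equiv), −78 °C; aq. Rochelle salt
Reagents that add atoms: none
Why: Kinetic deprotonation at C5' stores the enone as its lithium dienolate (transient enolate protection), so diisobutylaluminium hydride should reduce only the non-enolisable dioxolanone carbonyl to the lactol, and C-protonation on work-up returns the conjugated enone.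

Step 9
Reactants: 18 dibromomethane; 19 tributyltin chloride
Product: 21 (dibromomethyl)tributylstannane, via dibromomethyllithium 20 (not isolated)
Conditions: LDA (commercial solution), THF, −78 °C; then Bu3SnCl, −78 → 0 °C
Reagents that add atoms: none
Why: Deprotonation of CH2Br2 to the lithium carbenoid and its capture at tin should give the gem-dibromide needed for the stannyl olefination.

Step 10
Reactants: 17; 21
Product: 23 (4R,5S)-5-{[(tert-butyldimethylsilyl)oxy]methyl}-4-hydroxy-3,5-dimethyl-4-[(E)-2-(tributylstannyl)ethenyl]cyclohex-2-en-1-one, via hydroxy aldehyde 22 (not isolated)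
Conditions: CrCl2 (8 equiv), LiI (4 equiv), 21 (2.5 equiv), THF/DMF, 23 °C, dark
Reagents that add atoms: none
Why: The lactol should open with loss of pivalaldehyde to the α-hydroxy aldehyde, and Takai-type olefination with the gem-dichromium species from 21 (through its diiodide formed with LiI) should give the E-alkenylstannane and leave the 1'-hydroxyl free.

Step 11
Reactants: 23
Product: 24 (4R,5S)-4-hydroxy-5-(hydroxymethyl)-3,5-dimethyl-4-[(E)-2-(tributylstannyl)ethenyl]cyclohex-2-en-1-one
Conditions: HF·pyridine, pyridine, THF, 0 °C; used at once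
Reagents that add atoms: none
Why: Buffered fluoride should cleave the primary silyl ether while the alkenylstannane survives, and the weakly acidic medium keeps the freed 8'-hydroxyl from adding to C2' of the enone (oxa-Michael closure).

Step 12
Reactants: 25 dimethyl 3-hydroxy-3-methylpentanedioate
Product: 26 (S)-3-hydroxy-5-methoxy-3-methyl-5-oxopentanoic acid
Conditions: pig liver esterase, phosphate buffer pH 7.5, 25 °C, pH-stat (1 M NaOH); then HCl to pH 2, EtOAc
Reagents that add atoms: water, O
Why: Enzymatic desymmetrisation of the prochiral diester (enantiotopic-group-selective hydrolysis) should give the (S)-monoester, which becomes the 3R acyl group of the target once its free acid is esterified.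

Step 13
Reactants: 24; 26
Product: 27 [(1S,2R)-2-hydroxy-1,3-dimethyl-5-oxo-2-[(E)-2-(tributylstannyl)ethenyl]cyclohex-3-en-1-yl]methyl methyl (3R)-3-hydroxy-3-methylpentanedioate
Conditions: EDC·HCl (1.5 equiv), DMAP (0.2 equiv), 26 (1.5 equiv), CH2Cl2, 0 °C
Reagents that add atoms: none
Why: Steglich esterification should acylate the primary 8'-hydroxyl in preference to the two tertiary hydroxyls (1'-OH and the glutarate carbinol), and fast acylation at 0 °C should outrun the oxa-Michael closure.

Step 14
Reactants: 28 but-2-ynoic acid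
Product: 29 (Z)-3-iodobut-2-enoic acid
Conditions: NaI, AcOH, 115 °C
Reagents that add atoms: sodium iodide, [Na+].[I-]
Why: Anti hydroiodination of the ynoic acid (conjugate addition of iodide, then protonation) should give the Z-β-iodo acid with iodine cis to the carboxyl group.

Step 15
Reactants: 27; 29
Product: 30 (2Z,4E)-5-[(1R,6S)-1-hydroxy-6-({[(3R)-3-hydroxy-5-methoxy-3-methyl-5-oxopentanoyl]oxy}methyl)-2,6-dimethyl-4-oxocyclohex-2-en-1-yl]-3-methylpenta-2,4-dienoic acid (CNP0274837.1)
Conditions: Pd(MeCN)2Cl2 (5 mol%), DMF, 23 °C, dark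
Reagents that add atoms: none
Why: Stille coupling with retention at both alkenyl carbons joins C4 to C3 and should give the (2Z,4E)-dienoic acid directly, under neutral conditions that leave the enone, the tertiary alcohols and both esters untouched.

**Compound list**

1 | (S)-2-hydroxy-3-methylbutanoic acid | CC(C)[C@H](O)C(=O)O | starting material
2 | pivalaldehyde (2,2-dimethylpropanal) | CC(C)(C)C=O | starting material
3 | (2S,5S)-2-tert-butyl-5-(propan-2-yl)-1,3-dioxolan-4-one (cis) | CC(C)[C@@H]1O[C@H](C(C)(C)C)OC1=O | intermediate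
4 | 5-bromo-2-tert-butyl-5-(propan-2-yl)-1,3-dioxolan-4-one (acetal carbon as in 3, C5 epimers; not isolated) | CC(C)C1(Br)O[C@H](C(C)(C)C)OC1=O | intermediate
5 | (2S)-2-tert-butyl-5-(propan-2-ylidene)-1,3-dioxolan-4-one | CC(C)=C1O[C@H](C(C)(C)C)OC1=O | intermediate
6 | lithium dienolate of 5 (not isolated) | [Li+].CC(=C)C1=C([O-])O[C@@H](C(C)(C)C)O1 | intermediate
7 | (2S)-2-tert-butyl-4-(prop-1-en-2-yl)-5-[(trimethylsilyl)oxy]-1,3-dioxole | CC(=C)C1=C(O[Si](C)(C)C)O[C@@H](C(C)(C)C)O1 | intermediate
8 | 1-[(tert-butyldimethylsilyl)oxy]propan-2-one | CC(=O)CO[Si](C)(C)C(C)(C)C | starting material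
9 | triethyl phosphonoacetate | CCOC(=O)CP(=O)(OCC)OCC | starting material
10 | ethyl (E)-4-[(tert-butyldimethylsilyl)oxy]-3-methylbut-2-enoate | CCOC(=O)/C=C(\C)CO[Si](C)(C)C(C)(C)C | intermediate
11 | (E)-4-[(tert-butyldimethylsilyl)oxy]-3-methylbut-2-enoic acid | OC(=O)/C=C(\C)CO[Si](C)(C)C(C)(C)C | intermediate
12 | (E)-4-[(tert-butyldimethylsilyl)oxy]-3-methylbut-2-enoyl chloride | ClC(=O)/C=C(\C)CO[Si](C)(C)C(C)(C)C | intermediate
13 | (2S)-2-tert-butyl-5-{(5E)-7-[(tert-butyldimethylsilyl)oxy]-6-methyl-4-oxohept-5-en-2-ylidene}-1,3-dioxolan-4-one (alkylidene isomers; not isolated) | CC(CC(=O)/C=C(\C)CO[Si](C)(C)C(C)(C)C)=C1O[C@H](C(C)(C)C)OC1=O | intermediate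
14 | 1,8-diazabicyclo[5.4.0]undec-7-enium salt of the 3-oxido-hexatriene, the conjugate base of 13 (one resonance form; not isolated) | CC(C=C([O-])/C=C(\C)CO[Si](C)(C)C(C)(C)C)=C1O[C@H](C(C)(C)C)OC1=O.C1CCC2=[NH+]CCCN2CC1 | intermediate
15 | (2S,5R,10S)-2-tert-butyl-10-{[(tert-butyldimethylsilyl)oxy]methyl}-6,10-dimethyl-1,3-dioxaspiro[4.5]dec-6-ene-4,8-dione | CC(C)(C)[Si](C)(C)OC[C@]1(C)CC(=O)C=C(C)[C@@]12O[C@H](C(C)(C)C)OC2=O | intermediate
16 | lithium cross-conjugated dienolate of 15 (not isolated) | [Li+].CC(C)(C)[Si](C)(C)OC[C@]1(C)C=C([O-])C=C(C)[C@@]12O[C@H](C(C)(C)C)OC2=O | intermediate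
17 | (2S,5R,10S)-2-tert-butyl-10-{[(tert-butyldimethylsilyl)oxy]methyl}-4-hydroxy-6,10-dimethyl-1,3-dioxaspiro[4.5]dec-6-en-8-one (C4 epimers) | CC(C)(C)[Si](C)(C)OC[C@]1(C)CC(=O)C=C(C)[C@@]12O[C@H](C(C)(C)C)OC2O | intermediate
18 | dibromomethane | BrCBr | starting material
19 | tributyltin chloride (chlorotributylstannane) | CCCC[Sn](Cl)(CCCC)CCCC | starting material
20 | (dibromomethyl)lithium (not isolated) | [Li]C(Br)Br | intermediate
21 | (dibromomethyl)tributylstannane | CCCC[Sn](CCCC)(CCCC)C(Br)Br | intermediate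
22 | (1R,6S)-6-{[(tert-butyldimethylsilyl)oxy]methyl}-1-hydroxy-2,6-dimethyl-4-oxocyclohex-2-ene-1-carbaldehyde (not isolated) | CC(C)(C)[Si](C)(C)OC[C@]1(C)CC(=O)C=C(C)[C@]1(O)C=O | intermediate
23 | (4R,5S)-5-{[(tert-butyldimethylsilyl)oxy]methyl}-4-hydroxy-3,5-dimethyl-4-[(E)-2-(tributylstannyl)ethenyl]cyclohex-2-en-1-one | CC(C)(C)[Si](C)(C)OC[C@]1(C)CC(=O)C=C(C)[C@]1(O)/C=C/[Sn](CCCC)(CCCC)CCCC | intermediate
24 | (4R,5S)-4-hydroxy-5-(hydroxymethyl)-3,5-dimethyl-4-[(E)-2-(tributylstannyl)ethenyl]cyclohex-2-en-1-one | OC[C@]1(C)CC(=O)C=C(C)[C@]1(O)/C=C/[Sn](CCCC)(CCCC)CCCC | intermediate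
25 | dimethyl 3-hydroxy-3-methylpentanedioate | COC(=O)CC(C)(O)CC(=O)OC | starting material
26 | (S)-3-hydroxy-5-methoxy-3-methyl-5-oxopentanoic acid | COC(=O)C[C@@](C)(O)CC(=O)O | intermediate
27 | [(1S,2R)-2-hydroxy-1,3-dimethyl-5-oxo-2-[(E)-2-(tributylstannyl)ethenyl]cyclohex-3-en-1-yl]methyl methyl (3R)-3-hydroxy-3-methylpentanedioate | COC(=O)C[C@@](C)(O)CC(=O)OC[C@]1(C)CC(=O)C=C(C)[C@]1(O)/C=C/[Sn](CCCC)(CCCC)CCCC | intermediate
28 | but-2-ynoic acid | CC#CC(=O)O | starting material
29 | (Z)-3-iodobut-2-enoic acid | C/C(I)=C/C(=O)O | intermediate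
30 | (2Z,4E)-5-[(1R,6S)-1-hydroxy-6-({[(3R)-3-hydroxy-5-methoxy-3-methyl-5-oxopentanoyl]oxy}methyl)-2,6-dimethyl-4-oxocyclohex-2-en-1-yl]-3-methylpenta-2,4-dienoic acid | COC(=O)C[C@@](C)(O)CC(=O)OC[C@]1(C)CC(=O)C=C(C)[C@]1(O)/C=C/C(C)=C\C(=O)O | target

**Step count and risks**

Total steps: 15. Longest linear sequence: 9 (steps 1, 2, 3, 7, 8, 10, 11, 13, 15).

Step 7 (Proposed new method). What may go wrong: acylation of 7 at oxygen or at the ring carbon instead of C3'; a ring closure that stalls at 13 because two fully substituted termini must meet; or closure through the rotamer with the lactone carbonyl inside, which would invert C6' relative to C1'. Fallback with known reactions, from 10 and 7 back to 15: ester 10 is reduced with DIBAL-H to (E)-4-[(tert-butyldimethylsilyl)oxy]-3-methylbut-2-en-1-ol F1 and oxidised with MnO2 to (E)-4-[(tert-butyldimethylsilyl)oxy]-3-methylbut-2-enal F2. A BF3·OEt2-promoted vinylogous Mukaiyama aldol addition of 7 to F2 (terminal attack is the rule for silyl dienolates) gives (2S)-2-tert-butyl-5-{(5E)-7-[(tert-butyldimethylsilyl)oxy]-4-hydroxy-6-methylhept-5-en-2-ylidene}-1,3-dioxolan-4-one F3, and Dess–Martin oxidation gives 13 as an isolated compound. O-Silylation (TBSOTf, Et3N) gives the neutral triene (2S)-2-tert-butyl-5-{(5E)-4,7-bis[(tert-butyldimethylsilyl)oxy]-6-methylhepta-3,5-dien-2-ylidene}-1,3-dioxolan-4-one F4. Heating F4 in toluene (80–110 °C) should bring about a thermal disrotatory 6π electrocyclisation to (2S,5R,10S)-2-tert-butyl-8-[(tert-butyldimethylsilyl)oxy]-10-{[(tert-butyldimethylsilyl)oxy]methyl}-6,10-dimethyl-1,3-dioxaspiro[4.5]deca-6,8-dien-4-one F5. Brief hydrolysis of the enol ether (AcOH/THF/H2O, 0 °C) returns 15.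

Step 8. What may go wrong: incomplete enolisation lets hydride attack the enone carbonyl, or the lactol aluminate collapses and is reduced further. Fallback from 15 back to 23: excess DIBAL-H reduces both carbonyls to (2S,5R,10S)-2-tert-butyl-10-{[(tert-butyldimethylsilyl)oxy]methyl}-6,10-dimethyl-1,3-dioxaspiro[4.5]dec-6-ene-4,8-diol F6 (epimers at both carbinols). The chromium stannyl olefination with 21, run as in step 10, gives (4R,5S)-5-{[(tert-butyldimethylsilyl)oxy]methyl}-3,5-dimethyl-4-[(E)-2-(tributylstannyl)ethenyl]cyclohex-2-ene-1,4-diol F7. MnO2 then oxidises only the secondary allylic alcohol and returns 23.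

Step 10. What may go wrong: slow opening of the hindered lactol, sluggish addition of the gem-dichromium reagent to an aldehyde on a fully substituted carbon, or α-ketol rearrangement of the hydroxy aldehyde on the chromium Lewis acid. Fallback from 17 back to 23: Ohira–Bestmann homologation (dimethyl (1-diazo-2-oxopropyl)phosphonate, K2CO3, MeOH) converts the lactol into (4R,5S)-5-{[(tert-butyldimethylsilyl)oxy]methyl}-4-ethynyl-4-hydroxy-3,5-dimethylcyclohex-2-en-1-one F8. Pd(PPh3)2Cl2-catalysed syn-hydrostannation with Bu3SnH (THF, 0 °C; tin goes to the terminal carbon of the hindered propargylic alcohol) then gives 23.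

**Further compounds**

F1 | step 7 | (E)-4-[(tert-butyldimethylsilyl)oxy]-3-methylbut-2-en-1-ol | OC/C=C(\C)CO[Si](C)(C)C(C)(C)C
F2 | step 7 | (E)-4-[(tert-butyldimethylsilyl)oxy]-3-methylbut-2-enal | O=C/C=C(\C)CO[Si](C)(C)C(C)(C)C
F3 | step 7 | (2S)-2-tert-butyl-5-{(5E)-7-[(tert-butyldimethylsilyl)oxy]-4-hydroxy-6-methylhept-5-en-2-ylidene}-1,3-dioxolan-4-one | CC(CC(O)/C=C(\C)CO[Si](C)(C)C(C)(C)C)=C1O[C@H](C(C)(C)C)OC1=O
F4 | step 7 | (2S)-2-tert-butyl-5-{(5E)-4,7-bis[(tert-butyldimethylsilyl)oxy]-6-methylhepta-3,5-dien-2-ylidene}-1,3-dioxolan-4-one | CC(C=C(O[Si](C)(C)C(C)(C)C)/C=C(\C)CO[Si](C)(C)C(C)(C)C)=C1O[C@H](C(C)(C)C)OC1=O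
F5 | step 7 | (2S,5R,10S)-2-tert-butyl-8-[(tert-butyldimethylsilyl)oxy]-10-{[(tert-butyldimethylsilyl)oxy]methyl}-6,10-dimethyl-1,3-dioxaspiro[4.5]deca-6,8-dien-4-one | CC(C)(C)[Si](C)(C)OC[C@]1(C)C=C(O[Si](C)(C)C(C)(C)C)C=C(C)[C@@]12O[C@H](C(C)(C)C)OC2=O
F6 | step 8 | (2S,5R,10S)-2-tert-butyl-10-{[(tert-butyldimethylsilyl)oxy]methyl}-6,10-dimethyl-1,3-dioxaspiro[4.5]dec-6-ene-4,8-diol | CC(C)(C)[Si](C)(C)OC[C@]1(C)CC(O)C=C(C)[C@@]12O[C@H](C(C)(C)C)OC2O
F7 | step 8 | (4R,5S)-5-{[(tert-butyldimethylsilyl)oxy]methyl}-3,5-dimethyl-4-[(E)-2-(tributylstannyl)ethenyl]cyclohex-2-ene-1,4-diol | CC(C)(C)[Si](C)(C)OC[C@]1(C)CC(O)C=C(C)[C@]1(O)/C=C/[Sn](CCCC)(CCCC)CCCC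
F8 | step 10 | (4R,5S)-5-{[(tert-butyldimethylsilyl)oxy]methyl}-4-ethynyl-4-hydroxy-3,5-dimethylcyclohex-2-en-1-one | CC(C)(C)[Si](C)(C)OC[C@]1(C)CC(=O)C=C(C)[C@]1(O)C#C
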